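**Assumptions:** (5R)-5-(l-menthyloxy)-2(5H)-furanone (4) is taken as a catalogue chiral butenolide; if unavailable it is two steps from furfural and l-menthol. The benzylic carbinol centre in 5–7 is formed as an epimer mixture, which does not matter because step 5 ionises that carbon.

## Retrosynthetic overview

1. Target 9 ⇐ dibenzyl ether 8 by removing the two phenolic benzyl groups.
2. The THF ring is the only ring built and is closed last: C2–O bond by benzylic-cation cycloetherification of triol 7, which sets C2 trans to C3.
3. Triol 7 ⇐ lactone 5 by LiAlH4 opening of the butenolide template (both termini become CH2OH, menthol is lost) and reductive removal of the two SPh groups.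
4. Lactone 5 ⇐ one-pot Michael/aldol of ArC(SPh)2Li (from 3), butenolide 4 and aldehyde 1, which sets the two backbone stereocentres (C3 and C4 of the target).

## Route

**Step 1**
Reactants: 1, 4-(benzyloxy)-3-methoxybenzaldehyde (O-benzylvanillin); 2, thiophenol
Product: 3, 4-(benzyloxy)-3-methoxyphenyl-bis(phenylsulfanyl)methane
Conditions: PhSH (2.2 equiv), TMSCl, CH2Cl2, 0 °C → rt
Reagents that add atoms: thiophenol (2), Sc1ccccc1
Why: Acid-promoted dithioacetalisation of an aryl aldehyde; the aryl benzyl ether tolerates TMSCl/HCl, and no stereocentre is formed.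

**Step 2**
Reactants: 3; 4, (5R)-5-[(1R,2S,5R)-menthyloxy]furan-2(5H)-one; 1 (second equivalent)
Product: 5, (3S,4R,5R)-3-[(4-benzyloxy-3-methoxyphenyl)(hydroxy)methyl]-4-[(4-benzyloxy-3-methoxyphenyl)bis(phenylsulfanyl)methyl]-5-(l-menthyloxy)dihydrofuran-2(3H)-one, with 3,4-trans and 4,5-trans ring substituents and the carbinol as an epimer mixture
Conditions: 3, n-BuLi, THF, −78 °C; then 4, −78 °C, 1.5 h; then 1, −78 °C, 1 h; AcOH/NH4Cl quench at −78 °C
Reagents that add atoms: none (all atoms come from 1, 3 and 4)
Why: Tandem Michael addition/aldol on a γ-alkoxybutenolide: the soft sulfur-stabilised benzylic anion adds 1,4 anti to the C5 menthyloxy group (sets C4), and the lithium enolate is trapped by the aldehyde anti to the bulky C4 substituent (sets C3).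

**Step 3**
Reactants: 5
Product: 6, (2R,3R)-2-[(4-benzyloxy-3-methoxyphenyl)(hydroxy)methyl]-3-[(4-benzyloxy-3-methoxyphenyl)bis(phenylsulfanyl)methyl]butane-1,4-diol
Conditions: LiAlH4 (excess), THF, 0 °C → rt; Rochelle-salt work-up; menthol removed by chromatography
Reagents that add atoms: none
Why: Hydride reduction of the lactone carbonyl releases the C5 hemiacetal, which loses menthoxide to give an aldehyde that is also reduced, so both termini become CH2OH; dithioacetal and benzyl ethers are inert and neither stereocentre is epimerisable.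

**Step 4**
Reactants: 6
Product: 7, (2R,3R)-2-[(4-benzyloxy-3-methoxyphenyl)(hydroxy)methyl]-3-(4-benzyloxy-3-methoxybenzyl)butane-1,4-diol
Conditions: NiCl2·6H2O, NaBH4, MeOH–THF, 0 °C
Reagents that add atoms: none
Why: Nickel boride reductive desulfurisation converts ArC(SPh)2 to ArCH2 under conditions that should leave aryl benzyl ethers and the benzylic alcohol intact (Raney Ni is avoided because it risks debenzylation and benzylic C–O loss).

**Step 5**
Reactants: 7
Product: 8, [(2S,3R,4R)-2-(4-benzyloxy-3-methoxyphenyl)-4-(4-benzyloxy-3-methoxybenzyl)tetrahydrofuran-3-yl]methanol (di-O-benzyl-lariciresinol)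
Conditions: CSA (10 mol%), CH2Cl2 (0.01 M), 0 °C → rt; quench with NaHCO3 as soon as 7 is consumed
Reagents that add atoms: none (water is lost)
Why: SN1 cycloetherification: both carbinol epimers give the same p-alkoxybenzyl cation, which is captured by the C4 CH2OH to form the five-membered ring (the other CH2OH could only give an oxetane); the reversible closure places the aryl group trans to the C3 CH2OH and C4 benzyl, avoiding the all-cis isomer, which sets C2 as S.

**Step 6**
Reactants: 8
Product: 9, (+)-lariciresinol, 4-[(2S,3R,4R)-4-(4-hydroxy-3-methoxybenzyl)-3-(hydroxymethyl)tetrahydrofuran-2-yl]-2-methoxyphenol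
Conditions: H2 (1 atm), 10% Pd/C, EtOAc, rt; stop at consumption of 8
Reagents that add atoms: none
Why: Hydrogenolysis of aryl benzyl ethers is much faster than cleavage of the benzylic THF C–O bond in neutral EtOAc, so the ring and all three stereocentres are retained.

## Compound list

1 | 4-(benzyloxy)-3-methoxybenzaldehyde | COc1cc(C=O)ccc1OCc1ccccc1 | starting material
2 | thiophenol | Sc1ccccc1 | starting material
3 | 4-(benzyloxy)-3-methoxyphenyl-bis(phenylsulfanyl)methane | COc1cc(C(Sc2ccccc2)Sc2ccccc2)ccc1OCc1ccccc1 | intermediate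
4 | (5R)-5-[(1R,2S,5R)-menthyloxy]furan-2(5H)-one | O=C1C=C[C@H](O[C@@H]2C[C@H](C)CC[C@H]2C(C)C)O1 | starting material
5 | (3S,4R,5R) Michael/aldol adduct (carbinol epimer mixture) | O=C1[C@H](C(O)c2ccc(OCc3ccccc3)c(OC)c2)[C@@H](C(Sc2ccccc2)(Sc2ccccc2)c2ccc(OCc3ccccc3)c(OC)c2)[C@H](O[C@@H]2C[C@H](C)CC[C@H]2C(C)C)O1 | intermediate
6 | (2R,3R) triol bis(phenylsulfanyl)acetal (carbinol epimer mixture) | OC[C@H](C(O)c1ccc(OCc2ccccc2)c(OC)c1)[C@H](CO)C(Sc1ccccc1)(Sc1ccccc1)c1ccc(OCc2ccccc2)c(OC)c1 | intermediate
7 | (2R,3R)-2-[aryl(hydroxy)methyl]-3-(arylmethyl)butane-1,4-diol, aryl = 4-benzyloxy-3-methoxyphenyl (carbinol epimer mixture) | OC[C@H](C(O)c1ccc(OCc2ccccc2)c(OC)c1)[C@H](CO)Cc1ccc(OCc2ccccc2)c(OC)c1 | intermediate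
8 | di-O-benzyl-(+)-lariciresinol (2S,3R,4R) | COc1cc(C[C@H]2CO[C@H](c3ccc(OCc4ccccc4)c(OC)c3)[C@H]2CO)ccc1OCc1ccccc1 | intermediate
9 | (+)-lariciresinol (2S,3R,4R) | COc1cc(C[C@H]2CO[C@H](c3ccc(O)c(OC)c3)[C@H]2CO)ccc1O | target

## Summary

Total steps: 6. Longest linear sequence: 6 (from 1).

Steps most likely to fail, with fallbacks:

1. **Step 2** (three-component Michael/aldol: competing 1,2-addition, incomplete enolate trapping, retro-aldol). Fallback: set the C4 centre separately by Evans alkylation. The (S)-4-benzyloxazolidinone imide of 3-(4-benzyloxy-3-methoxyphenyl)propanoic acid is alkylated with tert-butyl bromoacetate, then LiBH4 and acid lactonisation give (R)-4-(4-benzyloxy-3-methoxybenzyl)dihydrofuran-2(3H)-one. A trans-selective LDA aldol of this lactone with 1, then LiAlH4, gives triol 7 without sulfur chemistry.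

2. **Step 5** (acid cyclisation: competing Friedel–Crafts closure onto the other aryl ring to an aryltetralin of the isolariciresinol type, or C2 epimer). Fallback: reverse the end-game. Hydrogenolyse the benzyl ethers of 7 first, then close the ring on the free bis-phenol through its para-quinone methide under near-neutral, mildly acidic conditions, making ring closure the final step.

3. **Step 6** (over-hydrogenolysis of the benzylic ring C–O bond to secoisolariciresinol). Fallback: change the protecting group from the start. Run steps 1–5 with TIPS-protected vanillin and finish with TBAF/AcOH, so no reductive step follows ring formation.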